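**Retrosynthetic overview**

- Side-chain carbons are numbered C1' (ring CH2) to C32'. MK-8 ⇒ its 1,4-dimethoxynaphthalene (quinone unmasked last) ⇒ C19'–C20' cut by a Zweifel olefination into a C16 homofarnesyl pinacol boronate and a C25 (Z)-alkenyl iodide that already carries the arene.
- Enabling feature: C19' is the hydrogen-free, methyl-bearing sp2 carbon of the C18'=C19' olefin and can be held as a configurationally stable alkenyllithium. C20' is a primary sp3 carbon separated from the C22'=C23' olefin by C21', so its boronate is an ordinary non-allylic alkylboron. Both carbons are nucleophiles joined oxidatively by I2, with inversion that turns the easily made Z-iodide into the 18'E olefin.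
- (Z)-Iodide ⇒ C18' aldehyde (α-iodo-ylide Wittig) ⇒ terminal allylic oxidation, bromination and cyanomethyl extension of the geranylgeranyl arene ⇒ aryl Grignard reagent + geranylgeranyl bromide. Boronate ⇒ farnesyl bromide + CH2(Bpin)2.
- No ring is formed: the benzo ring and the quinone ring (C1–C4, carried as the 1,4-dimethoxyarene from step 1 to step 11) both come from menadione.

Key step: step 11

Remark: commercial (2E,6E)-farnesyl bromide and (2E,6E,10E)-geranylgeraniol are taken as geometrically pure; every other olefin geometry is set or conserved in the route.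

**Route**

Step 1
Reactants: 1 menadione (2-methylnaphthalene-1,4-dione)
Product: 3 1,4-dimethoxy-2-methylnaphthalene, via menadiol 2 (not isolated)
Conditions: Na2S2O4, Bu4NBr (cat.), THF/H2O, rt; then KOH, Me2SO4, rt
Reagents that add atoms: dimethyl sulfate, COS(=O)(=O)OC
Why: Dithionite reduces the quinone to the hydroquinone, whose dianion is O-methylated twice under phase-transfer conditions (one-pot reductive methylation, Williamson ether synthesis).

Step 2
Reactants: 3 1,4-dimethoxy-2-methylnaphthalene
Product: 4 2-bromo-1,4-dimethoxy-3-methylnaphthalene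
Conditions: Br2, CH2Cl2, 0 °C
Reagents that add atoms: bromine, BrBr
Why: Electrophilic aromatic bromination should occur at C3, the only free position of the doubly methoxy-activated ring.

Step 3
Reactants: 5 (2E,6E,10E)-geranylgeraniol
Product: 6 (2E,6E,10E)-geranylgeranyl bromide
Conditions: PBr3, Et2O, −10 °C; used crude
Reagents that add atoms: phosphorus tribromide, BrP(Br)Br
Why: PBr3 converts the primary allylic alcohol into the bromide by SN2 displacement of the phosphite ester at low temperature, without allylic transposition or loss of the 2E geometry.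

Step 4
Reactants: 4 2-bromo-1,4-dimethoxy-3-methylnaphthalene; 6 (2E,6E,10E)-geranylgeranyl bromide
Product: 8 2-geranylgeranyl-1,4-dimethoxy-3-methylnaphthalene, via aryl Grignard reagent 7 (not isolated)
Conditions: Mg, THF, reflux; then CuBr·SMe2 (5 mol %), 6, −20 °C to rt
Reagents that add atoms: none
Why: Magnesium insertion gives the aryl Grignard reagent, and copper-catalysed allylic substitution should then take place at the primary α-carbon of 6 (SN2 and not SN2', the γ-carbon being fully substituted), so the arene–C1' bond forms with the 2'E olefin intact.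

Step 5
Reactants: 8 2-geranylgeranyl-1,4-dimethoxy-3-methylnaphthalene
Product: 9 terminal (E)-allylic alcohol (C16'-OH)
Conditions: SeO2 (10 mol %), salicylic acid (10 mol %), t-BuOOH (70% aq.), CH2Cl2, 0 °C to rt; stopped at partial conversion, 8 recycled
Reagents that add atoms: tert-butyl hydroperoxide, CC(C)(C)OO (oxygen source; the oxygen is transferred by way of SeO2, O=[Se]=O)
Why: SeO2-catalysed allylic oxidation (ene reaction then [2,3]-sigmatropic shift, Riley oxidation) should attack the most accessible, terminal isopropylidene group and oxidise its E-methyl group, which fixes the 14'E geometry of the new allylic alcohol.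

Step 6
Reactants: 9 terminal (E)-allylic alcohol
Product: 10 terminal (E)-allylic bromide (C16'-Br)
Conditions: CBr4, PPh3, CH2Cl2, 0 °C
Reagents that add atoms: carbon tetrabromide, BrC(Br)(Br)Br
Why: The Appel reaction replaces the primary allylic hydroxyl by bromide under neutral conditions through SN2 attack on the alkoxyphosphonium ion, keeping the 14'E geometry.

Step 7
Reactants: 10 terminal (E)-allylic bromide
Product: 11 C18' nitrile
Conditions: MeCN (5 equiv), n-BuLi (4.5 equiv), THF, −78 °C; then 10, −78 °C to −20 °C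
Reagents that add atoms: acetonitrile, CC#N
Why: Lithioacetonitrile in excess should alkylate the primary allylic bromide by SN2 displacement at C16', adding C17' and C18' in one operation (nitrile anion alkylation).

Step 8
Reactants: 11 C18' nitrile
Product: 13 C18' aldehyde, via N-aluminoimine 12 (not isolated)
Conditions: i-Bu2AlH (1.2 equiv), CH2Cl2, −78 °C; then 1 M HCl (aq), 0 °C
Reagents that add atoms: water, O (supplies the aldehyde oxygen on hydrolysis)
Why: i-Bu2AlH adds one hydride to the nitrile to give an N-aluminoimine that resists further reduction and is hydrolysed to the aldehyde on acidic work-up (partial reduction of a nitrile).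

Step 9
Reactants: 13 C18' aldehyde
Product: 14 (Z)-alkenyl iodide (18'Z, iodine on C19')
Conditions: EtPPh3I, n-BuLi, THF, 0 °C; I2, −78 °C; NaN(SiMe3)2, −20 °C; then 13, −78 °C to −20 °C
Reagents that add atoms: ethyltriphenylphosphonium iodide, CC[P+](c1ccccc1)(c1ccccc1)c1ccccc1.[I-]; iodine, II
Why: Wittig olefination with the non-stabilised α-iodo ylide Ph3P=C(I)CH3 (Stork–Zhao variant) runs under kinetic control through the cis-oxaphosphetane and should give the (Z)-2-iodo-2-alkene, with iodine cis to C17'.

Step 10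
Reactants: 15 (2E,6E)-farnesyl bromide
Product: 16 homofarnesyl pinacol boronate
Conditions: CH2(Bpin)2 (1.3 equiv), NaOt-Bu, THF, 0 °C to rt
Reagents that add atoms: bis[(pinacolato)boryl]methane, CC1(C)OB(CB2OC(C)(C)C(C)(C)O2)OC1(C)C
Why: tert-Butoxide removes one boryl group of the geminal bis(boronate) to give an α-boryl carbanion that should displace the primary allylic bromide by SN2 attack at the unhindered α-carbon (alkoxide-promoted deborylative alkylation), giving the one-carbon-homologated primary boronic ester with both olefins untouched.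

Step 11
Reactants: 14 (Z)-alkenyl iodide; 16 homofarnesyl pinacol boronate
Product: 20 menaquinone-8 hydroquinone dimethyl ether, via (Z)-alkenyllithium 17 (not isolated), via lithium boronate complex 18 (not isolated), via β-iodoboronic ester 19 (not isolated)
Conditions: t-BuLi (2.0 equiv), THF/Et2O, −78 °C; then 16, −78 °C; then I2 (1.1 equiv), THF, −78 °C; then NaOMe, MeOH, −78 °C to rt
Reagents that add atoms: none
Why: Iodine–lithium exchange with retention gives the (Z)-alkenyllithium, which adds to boron of 16 to form a tetracoordinate boronate with C17' cis to boron; I2 then forms an iodonium ion on this electron-rich alkenylboronate, the C20' methylene migrates from boron to C19' anti to the C–I bond (1,2-metallate rearrangement), and methoxide triggers anti elimination of iodide and boron (Zweifel olefination). The closest known reaction type is the iodine-mediated coupling of α-substituted alkenyllithiums with primary alkyl pinacol boronic esters to give trisubstituted olefins, formally an oxidative union of two nucleophilic carbons without a transition metal. No ring is closed and no stereocentre remains: the two transient stereocentres of the β-iodoboronate are set by the anti addition and consumed by the anti elimination, so the Z geometry of 14 is translated with inversion into the 18'E geometry of 20. The step needs chemoselectivity of I2 for the anionic alkenylboronate over the seven isolated trisubstituted olefins and the dimethoxynaphthalene, which the far higher nucleophilicity of the boronate, one equivalent of I2 and −78 °C should secure. It also needs exclusive migration of the homofarnesyl group, secured because the only other substituents on boron are the pinacol oxygens, while the homoallylic (not allylic) position of boron rules out allylic transposition.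

Step 12
Reactants: 20 menaquinone-8 hydroquinone dimethyl ether
Product: 21 menaquinone-8
Conditions: (NH4)2Ce(NO3)6 (2.5 equiv), MeCN/CH2Cl2/H2O, 0 °C
Reagents that add atoms: water, O (supplies both quinone oxygens)
Why: Tetravalent cerium oxidises the electron-rich 1,4-dimethoxyarene by two one-electron transfers with ipso attack of water and loss of two molecules of methanol (oxidative demethylation), which should restore the quinone at 0 °C without touching the isolated olefins.

**Compound list**

1 | menadione (2-methylnaphthalene-1,4-dione) | CC1=CC(=O)c2ccccc2C1=O | starting material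
2 | menadiol (2-methylnaphthalene-1,4-diol) | Cc1cc(O)c2ccccc2c1O | intermediate
3 | 1,4-dimethoxy-2-methylnaphthalene | COc1cc(C)c(OC)c2ccccc12 | intermediate
4 | 2-bromo-1,4-dimethoxy-3-methylnaphthalene | COc1c(Br)c(C)c(OC)c2ccccc12 | intermediate
5 | (2E,6E,10E)-geranylgeraniol, (2E,6E,10E)-3,7,11,15-tetramethylhexadeca-2,6,10,14-tetraen-1-ol | CC(C)=CCC/C(C)=C/CC/C(C)=C/CC/C(C)=C/CO | starting material
6 | (2E,6E,10E)-geranylgeranyl bromide | CC(C)=CCC/C(C)=C/CC/C(C)=C/CC/C(C)=C/CBr | intermediate
7 | (1,4-dimethoxy-3-methylnaphthalen-2-yl)magnesium bromide | COc1c([Mg]Br)c(C)c(OC)c2ccccc12 | intermediate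
8 | 1,4-dimethoxy-2-methyl-3-[(2E,6E,10E)-3,7,11,15-tetramethylhexadeca-2,6,10,14-tetraen-1-yl]naphthalene | CC(C)=CCC/C(C)=C/CC/C(C)=C/CC/C(C)=C/Cc1c(C)c(OC)c2ccccc2c1OC | intermediate
9 | (2E,6E,10E,14E)-16-(1,4-dimethoxy-3-methylnaphthalen-2-yl)-2,6,10,14-tetramethylhexadeca-2,6,10,14-tetraen-1-ol | OC/C(C)=C/CC/C(C)=C/CC/C(C)=C/CC/C(C)=C/Cc1c(C)c(OC)c2ccccc2c1OC | intermediate
10 | 2-[(2E,6E,10E,14E)-16-bromo-3,7,11,15-tetramethylhexadeca-2,6,10,14-tetraen-1-yl]-1,4-dimethoxy-3-methylnaphthalene | BrC/C(C)=C/CC/C(C)=C/CC/C(C)=C/CC/C(C)=C/Cc1c(C)c(OC)c2ccccc2c1OC | intermediate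
11 | (4E,8E,12E,16E)-18-(1,4-dimethoxy-3-methylnaphthalen-2-yl)-4,8,12,16-tetramethyloctadeca-4,8,12,16-tetraenenitrile | N#CCC/C(C)=C/CC/C(C)=C/CC/C(C)=C/CC/C(C)=C/Cc1c(C)c(OC)c2ccccc2c1OC | intermediate
12 | N-(diisobutylalumino)imine of aldehyde 13 | CC(C)C[Al](CC(C)C)N=CCC/C(C)=C/CC/C(C)=C/CC/C(C)=C/CC/C(C)=C/Cc1c(C)c(OC)c2ccccc2c1OC | intermediate
13 | (4E,8E,12E,16E)-18-(1,4-dimethoxy-3-methylnaphthalen-2-yl)-4,8,12,16-tetramethyloctadeca-4,8,12,16-tetraenal | O=CCC/C(C)=C/CC/C(C)=C/CC/C(C)=C/CC/C(C)=C/Cc1c(C)c(OC)c2ccccc2c1OC | intermediate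
14 | 2-[(2E,6E,10E,14E,18Z)-19-iodo-3,7,11,15-tetramethylicosa-2,6,10,14,18-pentaen-1-yl]-1,4-dimethoxy-3-methylnaphthalene | C/C(I)=C/CC/C(C)=C/CC/C(C)=C/CC/C(C)=C/CC/C(C)=C/Cc1c(C)c(OC)c2ccccc2c1OC | intermediate
15 | (2E,6E)-farnesyl bromide, (2E,6E)-1-bromo-3,7,11-trimethyldodeca-2,6,10-triene | CC(C)=CCC/C(C)=C/CC/C(C)=C/CBr | starting material
16 | 4,4,5,5-tetramethyl-2-[(3E,7E)-4,8,12-trimethyltrideca-3,7,11-trien-1-yl]-1,3,2-dioxaborolane (homofarnesyl pinacol boronate) | CC(C)=CCC/C(C)=C/CC/C(C)=C/CCB1OC(C)(C)C(C)(C)O1 | intermediate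
17 | (Z)-alkenyllithium from 14 (lithium on C19', cis to C17') | C/C([Li])=C/CC/C(C)=C/CC/C(C)=C/CC/C(C)=C/CC/C(C)=C/Cc1c(C)c(OC)c2ccccc2c1OC | intermediate
18 | lithium alkenyl(homofarnesyl)pinacolatoborate (boron on C19', cis to C17') | [Li+].CC(C)=CCC/C(C)=C/CC/C(C)=C/CC[B-]1(OC(C)(C)C(C)(C)O1)/C(C)=C\CC/C(C)=C/CC/C(C)=C/CC/C(C)=C/CC/C(C)=C/Cc1c(C)c(OC)c2ccccc2c1OC | intermediate
19 | β-iodoboronic ester (iodine on C18'; methyl, homofarnesyl and Bpin on C19'; anti adduct, racemic, one enantiomer drawn) | CC(C)=CCC/C(C)=C/CC/C(C)=C/CC[C@](C)(B1OC(C)(C)C(C)(C)O1)[C@H](I)CC/C(C)=C/CC/C(C)=C/CC/C(C)=C/CC/C(C)=C/Cc1c(C)c(OC)c2ccccc2c1OC | intermediate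
20 | 1,4-dimethoxy-2-methyl-3-[(2E,6E,10E,14E,18E,22E,26E)-3,7,11,15,19,23,27,31-octamethyldotriaconta-2,6,10,14,18,22,26,30-octaen-1-yl]naphthalene | CC(C)=CCC/C(C)=C/CC/C(C)=C/CC/C(C)=C/CC/C(C)=C/CC/C(C)=C/CC/C(C)=C/CC/C(C)=C/Cc1c(C)c(OC)c2ccccc2c1OC | intermediate
21 | menaquinone-8 | CC(C)=CCC/C(C)=C/CC/C(C)=C/CC/C(C)=C/CC/C(C)=C/CC/C(C)=C/CC/C(C)=C/CC/C(C)=C/CC1=C(C)C(=O)c2ccccc2C1=O | target

**Step count and risks**

Total step count: 12. Longest linear sequence: 10 steps (1, 2, 4, 5, 6, 7, 8, 9, 11, 12).

Steps most likely to fail: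

Step 11. Electrophilic iodination or iodomethoxylation of the isolated trisubstituted olefins may compete with attack of I2 on the boronate, or the migration/elimination sequence may lose stereospecificity, which would erode yield and the 18'E purity. The fallback sets out from 13 and 16 and comes back at 20, and uses no electrophilic halogen in the coupling. Wittig-type dichloromethylenation of 13 (PPh3, CCl4, MeCN) should give the 1,1-dichloroalkene F1. Oxidation of 16 (H2O2, NaOH, THF/H2O) should give homofarnesol F2, which I2/PPh3/imidazole should convert into homofarnesyl iodide F3, and iodine–lithium exchange (t-BuLi, Et2O, −78 °C) followed by ZnBr2 should give homofarnesylzinc bromide F4. Negishi coupling of F4 with F1 under PdCl2(DPEphos) catalysis, in which zerovalent palladium inserts into the C–Cl bond trans to the chain, should give the (Z)-chloroalkene F5 with the homofarnesyl group trans to C17'. A second Negishi coupling with MeZnBr under Pd(t-Bu3P)2 catalysis, with retention, should then give 20.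

Step 9. Incomplete Z selectivity, loss of iodine from the ylide and enolisation of the aldehyde may give a low yield of an iodide mixture that is hard to separate on a C25 hydrocarbon chain. The fallback sets out from 13 and 16 and comes back at 20, replacing the Wittig reaction and the stereoinverting coupling by a syn-hydrometalation and a stereoretentive coupling. Seyferth–Gilbert homologation of 13 with the Ohira–Bestmann reagent (K2CO3, MeOH) should give the terminal alkyne F6, and deprotonation and methylation (n-BuLi, then MeI) the 2-alkyne F7. Hydrozirconation with excess Cp2Zr(H)Cl under equilibrating conditions (syn addition, zirconium at the less hindered methyl-bearing carbon) followed by I2 should give the (E)-alkenyl iodide F8. Treatment of 16 with KHF2 (MeOH/H2O) should give potassium homofarnesyltrifluoroborate F9, and Suzuki–Miyaura coupling of F8 with F9 (PdCl2(dppf), Cs2CO3, THF/H2O, 80 °C) with retention should give 20.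

Step 5. Oxidation may spread to the internal olefins or the ring-bound CH2 and run on to the enal before useful conversion is reached. The fallback sets out from 8 and comes back at 9, and rebuilds the terminal olefin instead of oxidising it. Terminal-selective bromohydrin formation (NBS, THF/H2O, 0 °C) should give the bromohydrin F10, and K2CO3 in MeOH the terminal epoxide F11. Cleavage with HIO4 (THF/H2O) should give the aldehyde F12, E-selective Wittig olefination with Ph3P=C(CH3)CO2Et (CH2Cl2, rt) the (E)-enoate F13, and reduction with i-Bu2AlH (CH2Cl2, −78 °C) 9.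

Further compounds
F1 | step 11 | 2-[(2E,6E,10E,14E)-19,19-dichloro-3,7,11,15-tetramethylnonadeca-2,6,10,14,18-pentaen-1-yl]-1,4-dimethoxy-3-methylnaphthalene | ClC(Cl)=CCC/C(C)=C/CC/C(C)=C/CC/C(C)=C/CC/C(C)=C/Cc1c(C)c(OC)c2ccccc2c1OC
F2 | step 11 | homofarnesol, (3E,7E)-4,8,12-trimethyltrideca-3,7,11-trien-1-ol | CC(C)=CCC/C(C)=C/CC/C(C)=C/CCO
F3 | step 11 | homofarnesyl iodide, (3E,7E)-1-iodo-4,8,12-trimethyltrideca-3,7,11-triene | CC(C)=CCC/C(C)=C/CC/C(C)=C/CCI
F4 | step 11 | homofarnesylzinc bromide | CC(C)=CCC/C(C)=C/CC/C(C)=C/CC[Zn]Br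
F5 | step 11 | 2-[(2E,6E,10E,14E,18Z,22E,26E)-19-chloro-3,7,11,15,23,27,31-heptamethyldotriaconta-2,6,10,14,18,22,26,30-octaen-1-yl]-1,4-dimethoxy-3-methylnaphthalene | CC(C)=CCC/C(C)=C/CC/C(C)=C/CC/C(Cl)=C/CC/C(C)=C/CC/C(C)=C/CC/C(C)=C/CC/C(C)=C/Cc1c(C)c(OC)c2ccccc2c1OC
F6 | step 9 | 1,4-dimethoxy-2-methyl-3-[(2E,6E,10E,14E)-3,7,11,15-tetramethylnonadeca-2,6,10,14-tetraen-18-yn-1-yl]naphthalene | C#CCC/C(C)=C/CC/C(C)=C/CC/C(C)=C/CC/C(C)=C/Cc1c(C)c(OC)c2ccccc2c1OC
F7 | step 9 | 1,4-dimethoxy-2-methyl-3-[(2E,6E,10E,14E)-3,7,11,15-tetramethylicosa-2,6,10,14-tetraen-18-yn-1-yl]naphthalene | CC#CCC/C(C)=C/CC/C(C)=C/CC/C(C)=C/CC/C(C)=C/Cc1c(C)c(OC)c2ccccc2c1OC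
F8 | step 9 | 2-[(2E,6E,10E,14E,18E)-19-iodo-3,7,11,15-tetramethylicosa-2,6,10,14,18-pentaen-1-yl]-1,4-dimethoxy-3-methylnaphthalene | C/C(I)=C\CC/C(C)=C/CC/C(C)=C/CC/C(C)=C/CC/C(C)=C/Cc1c(C)c(OC)c2ccccc2c1OC
F9 | step 9 | potassium trifluoro[(3E,7E)-4,8,12-trimethyltrideca-3,7,11-trien-1-yl]borate | [K+].CC(C)=CCC/C(C)=C/CC/C(C)=C/CC[B-](F)(F)F
F10 | step 5 | (6E,10E,14E)-3-bromo-16-(1,4-dimethoxy-3-methylnaphthalen-2-yl)-2,6,10,14-tetramethylhexadeca-6,10,14-trien-2-ol (racemic) | CC(C)(O)C(Br)CC/C(C)=C/CC/C(C)=C/CC/C(C)=C/Cc1c(C)c(OC)c2ccccc2c1OC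
F11 | step 5 | 3-[(3E,7E,11E)-13-(1,4-dimethoxy-3-methylnaphthalen-2-yl)-3,7,11-trimethyltrideca-3,7,11-trien-1-yl]-2,2-dimethyloxirane (racemic) | CC1(C)OC1CC/C(C)=C/CC/C(C)=C/CC/C(C)=C/Cc1c(C)c(OC)c2ccccc2c1OC
F12 | step 5 | (4E,8E,12E)-14-(1,4-dimethoxy-3-methylnaphthalen-2-yl)-4,8,12-trimethyltetradeca-4,8,12-trienal | O=CCC/C(C)=C/CC/C(C)=C/CC/C(C)=C/Cc1c(C)c(OC)c2ccccc2c1OC
F13 | step 5 | ethyl (2E,6E,10E,14E)-16-(1,4-dimethoxy-3-methylnaphthalen-2-yl)-2,6,10,14-tetramethylhexadeca-2,6,10,14-tetraenoate | CCOC(=O)/C(C)=C/CC/C(C)=C/CC/C(C)=C/CC/C(C)=C/Cc1c(C)c(OC)c2ccccc2c1OC
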